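**Strategy**

Side chain numbering: C1 (OCH2) to C8. Everything rests on cutting C1–C2. The key step exploits the O–C1–C2–O glycol pattern beside the C3=CH2 methylidene: C2 is latent as the formyl carbon of an α-methylene aldehyde, and C1, the methylene on the phenolic oxygen of the benzoate ring, as an aryloxymethylzinc. A titanium/bis(sulfonamide)-catalysed addition joins the vanillate fragment to the complete C2–C8 chain and sets C2 as the (R)-carbinol in one operation. Its precursor pair is an iodomethyl aryl ether and a 2-methylene aldehyde whose C5 ketone travels as a silyl-protected carbinol; mesylate displacement by hydrogen peroxide then inverts C2 to the (S)-hydroperoxide.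

Key step: step 6

**Remarks on the chemistry (assumptions)**

- The target is treated as the open γ-hydroperoxy ketone; any ring–chain equilibrium with the 1,2-dioxan-3-ol form does not change the route.
- C5 is deliberately made racemic, so compounds 13–17 are pairs of C5 epimers; the pair merges into one compound in step 11.
- The (1R,2R)-bis(triflamide) ligand is assumed to deliver the zinc-bound group to the aldehyde Si face, as it does for simple dialkylzincs. The configuration of 13 is to be checked (Mosher esters); if the sense is opposite, the (1S,2S)-ligand is used.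
- Compounds 15–19 are peroxides and are to be handled cold and on small scale.

**Route**

Step 1
Reactants: 1 methyl vanillate (methyl 4-hydroxy-3-methoxybenzoate)
Product: 2 methyl 3-methoxy-4-[(methylsulfanyl)methoxy]benzoate
Conditions: NaH, ClCH2SMe, NaI (cat.), DMF, 0 °C → rt
Reagents that add atoms: chloromethyl methyl sulfide, CSCCl
Why: Williamson-type O-alkylation of the phenoxide by the highly reactive α-chloro sulfide gives the methylthiomethyl ether; the benzoate ester is inert to these conditions.

Step 2
Reactants: 2 methyl 3-methoxy-4-[(methylsulfanyl)methoxy]benzoate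
Product: 4 methyl 4-(iodomethoxy)-3-methoxybenzoate, via chloromethyl ether 3 (not isolated)
Conditions: SO2Cl2, CH2Cl2, 0 °C; evaporate; NaI, acetone, rt, dark; used at once
Reagents that add atoms: sodium iodide, [Na+].[I-]; sulfuryl chloride, O=S(=O)(Cl)Cl (chlorine of 3 only)
Why: Chlorinolysis of the O,S-acetal (S-chlorosulfonium, then chloride attack at the OCH2 carbon with loss of MeSCl) gives the aryl chloromethyl ether, and a Finkelstein exchange gives the iodide needed for iodine–zinc exchange; the ester-deactivated ring should resist chlorination at 0 °C.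

Step 3
Reactants: 5 methallyl alcohol (2-methylprop-2-en-1-ol); 6 prenal (3-methylbut-2-enal)
Product: 8 racemic 6-methyl-2-methylidenehept-5-ene-1,4-diol, via dilithiated methallyl alcohol 7 (not isolated)
Conditions: n-BuLi (2.2 equiv), TMEDA, Et2O–hexane, 0 °C → rt; then 6, −78 °C; aq. NH4Cl
Reagents that add atoms: n-butyllithium, [Li]CCCC (lithium of 7 only)
Why: O,C-double deprotonation gives a 2-(oxidomethyl)allyllithium whose symmetric allyl terminus adds 1,2 to the β,β-disubstituted enal (carbonyl addition of an allylic dianion), creating C5 as a racemic carbinol that is oxidised later.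

Step 4
Reactants: 8 racemic 6-methyl-2-methylidenehept-5-ene-1,4-diol
Product: 10 racemic 4-[(tert-butyldimethylsilyl)oxy]-6-methyl-2-methylidene-1-[(triethylsilyl)oxy]hept-5-ene, via mono-TES ether 9 (not isolated)
Conditions: TESCl (1.0 equiv), imidazole, DMF, −40 °C; then TBSCl, rt
Reagents that add atoms: chlorotriethylsilane, CC[Si](Cl)(CC)CC; tert-butyldimethylsilyl chloride, CC(C)(C)[Si](C)(C)Cl
Why: The unhindered primary allylic hydroxyl is silylated selectively by one equivalent of TESCl at low temperature, and the remaining secondary hydroxyl is then capped as the more robust TBS ether in the same pot (differential silylation).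

Step 5
Reactants: 10 racemic 4-[(tert-butyldimethylsilyl)oxy]-6-methyl-2-methylidene-1-[(triethylsilyl)oxy]hept-5-ene
Product: 11 racemic 4-[(tert-butyldimethylsilyl)oxy]-6-methyl-2-methylidenehept-5-enal
Conditions: (COCl)2, DMSO, CH2Cl2, −78 → −40 °C; Et3N, −78 → 0 °C; used cold and without delay
Reagents that add atoms: none
Why: Under Swern conditions a primary triethylsilyl ether is cleaved by the chlorosulfonium salt and oxidised directly to the aldehyde while the secondary TBS ether is untouched (selective oxidative desilylation), which avoids handling a free hydroxy aldehyde.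

Step 6
Reactants: 4 methyl 4-(iodomethoxy)-3-methoxybenzoate (about 3 equiv); 11 racemic 4-[(tert-butyldimethylsilyl)oxy]-6-methyl-2-methylidenehept-5-enal
Product: 13 methyl 4-{[(2R)-5-[(tert-butyldimethylsilyl)oxy]-2-hydroxy-7-methyl-3-methylideneoct-6-en-1-yl]oxy}-3-methoxybenzoate as a pair of C5 epimers, via bis(aryloxymethyl)zinc 12 (not isolated)
Conditions: Et2Zn (0.55 equiv per 4), toluene, −10 → 0 °C, volatiles removed in vacuo; then Ti(OiPr)4, (1R,2R)-1,2-bis(trifluoromethanesulfonamido)cyclohexane (8 mol %), toluene, −20 °C; aq. NH4Cl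
Reagents that add atoms: diethylzinc, CC[Zn]CC (zinc of 12 only)
Why: Iodine–zinc exchange of the α-oxygen-activated iodide 4 gives the bis(aryloxymethyl)zinc 12, and one aryloxymethyl group is transferred within a chiral titanium bis(sulfonamide) complex to the titanium-activated formyl group of 11, forming the C1–C2 bond by 1,2-addition. The closest known reaction type is the titanium/trans-1,2-bis(triflamido)cyclohexane-catalysed enantioselective addition of functionalised diorganozincs, including acyloxymethylzincs, to aldehydes. No ring is closed. The C2 stereocentre is set by the catalyst: the (1R,2R)-ligand should direct the group to the Si face of the aldehyde, which here corresponds to the (2R)-carbinol, and α-branched enals are favourable substrates for this catalyst system. The remote racemic C5 centre should not interfere and only leads to two C5 epimers. The step needs 1,2- over 1,4-addition and aldehyde over ester attack, which the low basicity of diorganozincs and selective Ti activation of the aldehyde should secure, and it needs the α-aryloxy zinc not to α-eliminate, which the poor leaving-group ability of aryloxide compared with the iodide of a Simmons–Smith carbenoid should secure.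

Step 7
Reactants: 13 methyl 4-{[(2R)-5-[(tert-butyldimethylsilyl)oxy]-2-hydroxy-7-methyl-3-methylideneoct-6-en-1-yl]oxy}-3-methoxybenzoate
Product: 14 methyl 4-{[(2R)-5-[(tert-butyldimethylsilyl)oxy]-2-(methanesulfonyloxy)-7-methyl-3-methylideneoct-6-en-1-yl]oxy}-3-methoxybenzoate
Conditions: MsCl, Et3N, CH2Cl2, −30 °C; used crude
Reagents that add atoms: methanesulfonyl chloride, CS(=O)(=O)Cl
Why: O-Sulfonylation leaves the C2–O bond intact, so the (2R) configuration is retained, and the low temperature suppresses ionisation of the allylic mesylate.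

Step 8
Reactants: 14 methyl 4-{[(2R)-5-[(tert-butyldimethylsilyl)oxy]-2-(methanesulfonyloxy)-7-methyl-3-methylideneoct-6-en-1-yl]oxy}-3-methoxybenzoate
Product: 15 methyl 4-{[(2S)-5-[(tert-butyldimethylsilyl)oxy]-2-hydroperoxy-7-methyl-3-methylideneoct-6-en-1-yl]oxy}-3-methoxybenzoate
Conditions: 50% aq. H2O2 (excess), KOH (1.5 equiv), THF–MeOH, 0 °C
Reagents that add atoms: hydrogen peroxide, OO
Why: Hydroperoxide anion, a weakly basic α-effect nucleophile, displaces the allylic secondary mesylate by SN2 with inversion to the (2S)-hydroperoxide (sulfonate perhydrolysis); with no C5 ketone present there is no enone epoxidation, β,γ-to-α,β isomerisation or carbonyl participation, and the TBS ether blocks tetrahydrofuran formation.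

Step 9
Reactants: 15 methyl 4-{[(2S)-5-[(tert-butyldimethylsilyl)oxy]-2-hydroperoxy-7-methyl-3-methylideneoct-6-en-1-yl]oxy}-3-methoxybenzoate
Product: 16 methyl 4-{[(2S)-5-[(tert-butyldimethylsilyl)oxy]-2-[(2-methoxypropan-2-yl)peroxy]-7-methyl-3-methylideneoct-6-en-1-yl]oxy}-3-methoxybenzoate
Conditions: 2-methoxypropene, PPTS (cat.), CH2Cl2, 0 °C
Reagents that add atoms: 2-methoxypropene, C=C(C)OC
Why: Acid-catalysed addition of the hydroperoxide O–H to the enol ether gives the monoperoxyketal, a standard hydroperoxide protection that tolerates fluoride and Dess–Martin oxidation.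

Step 10
Reactants: 16 methyl 4-{[(2S)-5-[(tert-butyldimethylsilyl)oxy]-2-[(2-methoxypropan-2-yl)peroxy]-7-methyl-3-methylideneoct-6-en-1-yl]oxy}-3-methoxybenzoate
Product: 17 methyl 4-{[(2S)-5-hydroxy-2-[(2-methoxypropan-2-yl)peroxy]-7-methyl-3-methylideneoct-6-en-1-yl]oxy}-3-methoxybenzoate
Conditions: TBAF, AcOH (1 equiv each), THF, 0 °C → rt
Reagents that add atoms: none
Why: Fluoride-mediated Si–O cleavage frees the C5 carbinol, and buffering with acetic acid keeps the medium non-basic so that the peroxyketal and the methyl ester survive.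

Step 11
Reactants: 17 methyl 4-{[(2S)-5-hydroxy-2-[(2-methoxypropan-2-yl)peroxy]-7-methyl-3-methylideneoct-6-en-1-yl]oxy}-3-methoxybenzoate
Product: 18 methyl 3-methoxy-4-{[(2S)-2-[(2-methoxypropan-2-yl)peroxy]-7-methyl-3-methylidene-5-oxooct-6-en-1-yl]oxy}benzoate
Conditions: Dess–Martin periodinane, NaHCO3, CH2Cl2, 0 °C → rt
Reagents that add atoms: none
Why: Dess–Martin oxidation of the allylic C5 carbinol under buffered neutral conditions gives the dimethyl enone, merges the two C5 epimers into one compound and leaves the β,γ-alkene out of conjugation.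

Step 12
Reactants: 18 methyl 3-methoxy-4-{[(2S)-2-[(2-methoxypropan-2-yl)peroxy]-7-methyl-3-methylidene-5-oxooct-6-en-1-yl]oxy}benzoate
Product: 19 methyl 4-{[(2S)-2-hydroperoxy-7-methyl-3-methylidene-5-oxooct-6-en-1-yl]oxy}-3-methoxybenzoate (CNP0338697.1)
Conditions: AcOH–THF–H2O (4:2:1), rt
Reagents that add atoms: none
Why: Mild aqueous acid hydrolyses the peroxyketal at its ketal carbon (releasing acetone and methanol) without touching the C2–O bond, so the (2S)-hydroperoxide is liberated with its configuration intact.

**Compound list**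

1 | methyl vanillate (methyl 4-hydroxy-3-methoxybenzoate) | COC(=O)c1ccc(O)c(OC)c1 | starting material
2 | methyl 3-methoxy-4-[(methylsulfanyl)methoxy]benzoate | COC(=O)c1ccc(OCSC)c(OC)c1 | intermediate
3 | methyl 4-(chloromethoxy)-3-methoxybenzoate | COC(=O)c1ccc(OCCl)c(OC)c1 | intermediate
4 | methyl 4-(iodomethoxy)-3-methoxybenzoate | COC(=O)c1ccc(OCI)c(OC)c1 | intermediate
5 | methallyl alcohol (2-methylprop-2-en-1-ol) | C=C(C)CO | starting material
6 | prenal (3-methylbut-2-enal) | CC(C)=CC=O | starting material
7 | dilithiated methallyl alcohol (lithium 2-(lithiomethyl)prop-2-en-1-olate) | [Li]CC(=C)CO[Li] | intermediate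
8 | racemic 6-methyl-2-methylidenehept-5-ene-1,4-diol | C=C(CO)CC(O)C=C(C)C | intermediate
9 | racemic 6-methyl-2-methylidene-1-[(triethylsilyl)oxy]hept-5-en-4-ol | C=C(CO[Si](CC)(CC)CC)CC(O)C=C(C)C | intermediate
10 | racemic 4-[(tert-butyldimethylsilyl)oxy]-6-methyl-2-methylidene-1-[(triethylsilyl)oxy]hept-5-ene | C=C(CO[Si](CC)(CC)CC)CC(O[Si](C)(C)C(C)(C)C)C=C(C)C | intermediate
11 | racemic 4-[(tert-butyldimethylsilyl)oxy]-6-methyl-2-methylidenehept-5-enal | C=C(C=O)CC(O[Si](C)(C)C(C)(C)C)C=C(C)C | intermediate
12 | bis{[2-methoxy-4-(methoxycarbonyl)phenoxy]methyl}zinc | COC(=O)c1ccc(OC[Zn]COc2ccc(C(=O)OC)cc2OC)c(OC)c1 | intermediate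
13 | methyl 4-{[(2R)-5-[(tert-butyldimethylsilyl)oxy]-2-hydroxy-7-methyl-3-methylideneoct-6-en-1-yl]oxy}-3-methoxybenzoate (C5 epimers) | C=C(CC(O[Si](C)(C)C(C)(C)C)C=C(C)C)[C@H](COc1ccc(C(=O)OC)cc1OC)O | intermediate
14 | methyl 4-{[(2R)-5-[(tert-butyldimethylsilyl)oxy]-2-(methanesulfonyloxy)-7-methyl-3-methylideneoct-6-en-1-yl]oxy}-3-methoxybenzoate (C5 epimers) | C=C(CC(O[Si](C)(C)C(C)(C)C)C=C(C)C)[C@H](COc1ccc(C(=O)OC)cc1OC)OS(C)(=O)=O | intermediate
15 | methyl 4-{[(2S)-5-[(tert-butyldimethylsilyl)oxy]-2-hydroperoxy-7-methyl-3-methylideneoct-6-en-1-yl]oxy}-3-methoxybenzoate (C5 epimers) | C=C(CC(O[Si](C)(C)C(C)(C)C)C=C(C)C)[C@@H](COc1ccc(C(=O)OC)cc1OC)OO | intermediate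
16 | methyl 4-{[(2S)-5-[(tert-butyldimethylsilyl)oxy]-2-[(2-methoxypropan-2-yl)peroxy]-7-methyl-3-methylideneoct-6-en-1-yl]oxy}-3-methoxybenzoate (C5 epimers) | C=C(CC(O[Si](C)(C)C(C)(C)C)C=C(C)C)[C@@H](COc1ccc(C(=O)OC)cc1OC)OOC(C)(C)OC | intermediate
17 | methyl 4-{[(2S)-5-hydroxy-2-[(2-methoxypropan-2-yl)peroxy]-7-methyl-3-methylideneoct-6-en-1-yl]oxy}-3-methoxybenzoate (C5 epimers) | C=C(CC(O)C=C(C)C)[C@@H](COc1ccc(C(=O)OC)cc1OC)OOC(C)(C)OC | intermediate
18 | methyl 3-methoxy-4-{[(2S)-2-[(2-methoxypropan-2-yl)peroxy]-7-methyl-3-methylidene-5-oxooct-6-en-1-yl]oxy}benzoate | C=C(CC(=O)C=C(C)C)[C@@H](COc1ccc(C(=O)OC)cc1OC)OOC(C)(C)OC | intermediate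
19 | methyl 4-{[(2S)-2-hydroperoxy-7-methyl-3-methylidene-5-oxooct-6-en-1-yl]oxy}-3-methoxybenzoate (CNP0338697.1) | C=C(CC(=O)C=C(C)C)[C@@H](COc1ccc(C(=O)OC)cc1OC)OO | target

**Step count**

Total step count: 12. Longest linear sequence: 10 steps (steps 3–12, from methallyl alcohol and prenal).

**Steps most likely to fail, with fallbacks**

Step 6 (key step). The aryloxymethylzinc may decompose by α-elimination before it is transferred, the zinc-bound group may transfer sluggishly, or facial discrimination at the α-methylene aldehyde may be poor. The fallback separates bond formation from stereocontrol and sets out from 4 and 11. Iodine–magnesium exchange of 4 with i-PrMgCl·LiCl in THF at −78 °C should give [2-methoxy-4-(methoxycarbonyl)phenoxy]methylmagnesium chloride F1. Addition of 11 at −78 °C should give the carbinol methyl 4-{[5-[(tert-butyldimethylsilyl)oxy]-2-hydroxy-7-methyl-3-methylideneoct-6-en-1-yl]oxy}-3-methoxybenzoate F2 as a mixture of all C2/C5 stereoisomers. Dess–Martin oxidation should give the α-methylene ketone methyl 4-{[5-[(tert-butyldimethylsilyl)oxy]-7-methyl-3-methylidene-2-oxooct-6-en-1-yl]oxy}-3-methoxybenzoate F3. Corey–Bakshi–Shibata reduction with the (R)-oxazaborolidine and catecholborane at −78 °C (the 1,1-disubstituted vinyl group acting as the large substituent) should then return the route to 13.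

Step 8. The hydroperoxide anion may attack the methylidene terminus (SN2′), the mesylate may be lost by E2 toward C1, and the benzoate may suffer perhydrolysis in aqueous alkaline peroxide. The fallback replaces free peroxide anion in a protic medium by alkylation of a protected hydroperoxide under aprotic conditions; it sets out from 13 and comes back at 16, bypassing 15. Alcohol 13 is converted (NsCl, Et3N, DMAP, CH2Cl2, 0 °C) into the (2R)-4-nitrobenzenesulfonate of 13 F4. This is treated with 2-methoxyprop-2-yl hydroperoxide F5 (made by ozonolysis of 2,3-dimethylbut-2-ene in methanol) and CsOH·H2O in DMF at 0 °C, which should give the peroxyketal 16 directly with inversion at C2.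

Step 3. C-metalation of methallyl alcohol may be incomplete, and the basic allyllithium may deprotonate prenal at its γ-methyl groups instead of adding to the carbonyl. The fallback uses a non-basic allylmetal; it sets out from 6 and comes back at 8. Zinc-mediated Barbier (Reformatsky-type) allylation of 6 with ethyl 2-(bromomethyl)acrylate (Zn, THF–aq. NH4Cl) should give ethyl 4-hydroxy-6-methyl-2-methylidenehept-5-enoate F6, which lactonises to 3-methylidene-5-(2-methylprop-1-en-1-yl)oxolan-2-one F7. Reduction with excess DIBAL-H (CH2Cl2, −78 → 0 °C) should then give diol 8.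

**Further compounds**

F1 | step 6 | [2-methoxy-4-(methoxycarbonyl)phenoxy]methylmagnesium chloride | COC(=O)c1ccc(OC[Mg]Cl)c(OC)c1
F2 | step 6 | methyl 4-{[5-[(tert-butyldimethylsilyl)oxy]-2-hydroxy-7-methyl-3-methylideneoct-6-en-1-yl]oxy}-3-methoxybenzoate (all C2/C5 stereoisomers) | C=C(CC(O[Si](C)(C)C(C)(C)C)C=C(C)C)C(O)COc1ccc(C(=O)OC)cc1OC
F3 | step 6 | methyl 4-{[5-[(tert-butyldimethylsilyl)oxy]-7-methyl-3-methylidene-2-oxooct-6-en-1-yl]oxy}-3-methoxybenzoate (racemic at C5) | C=C(CC(O[Si](C)(C)C(C)(C)C)C=C(C)C)C(=O)COc1ccc(C(=O)OC)cc1OC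
F4 | step 8 | (2R)-4-nitrobenzenesulfonate of 13 (C5 epimers) | C=C(CC(O[Si](C)(C)C(C)(C)C)C=C(C)C)[C@H](COc1ccc(C(=O)OC)cc1OC)OS(=O)(=O)c1ccc(cc1)[N+](=O)[O-]
F5 | step 8 | 2-methoxyprop-2-yl hydroperoxide | COC(C)(C)OO
F6 | step 3 | racemic ethyl 4-hydroxy-6-methyl-2-methylidenehept-5-enoate | C=C(CC(O)C=C(C)C)C(=O)OCC
F7 | step 3 | racemic 3-methylidene-5-(2-methylprop-1-en-1-yl)oxolan-2-one | C=C1CC(C=C(C)C)OC1=O
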